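The flavonol is disconnected at O1–C8a and C4a–C4, the two bonds that join ring A to ring C. The ring oxygen O1 and the ketone carbon C4 sit on neighbouring ring A carbons (C8a and C4a), and C4a is flanked by the oxygenated C5. The pair C8a/C4a is therefore treated as the triple bond of a 3,5-bis(alkoxy)benzyne, and O1 with C4=O as the CO2H group of a ring B arylpropiolic acid. One operation inserts the aryne into the acid C–O bond and gives an ortho-hydroxyaryl ynone holding the whole carbon skeleton. The precursors are a 2-silylaryl triflate and the propiolic acid.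

Key step: step 8

Assumption: sulfate monoesters are drawn as free acids. Because aryl hydrogen sulfates hydrolyse readily in that state, compound 21 is isolated and hydrogenolysed as its dipotassium salt, and the acid form of the target is released only in the final cold acidification.

Step 1
Reactants: 1 3,4-dihydroxybenzaldehyde
Product: 2 3-hydroxy-4-(methoxymethoxy)benzaldehyde
Conditions: MOMCl (1.05 equiv), K2CO3 (1.1 equiv), acetone, 0 °C to rt
Reagents that add atoms: chloromethyl methyl ether, COCCl
Why: The 4-hydroxyl, para to the formyl group, is the more acidic phenol, so one equivalent of mild base should give its phenoxide, which is alkylated selectively (Williamson etherification).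

Step 2
Reactants: 2 3-hydroxy-4-(methoxymethoxy)benzaldehyde
Product: 3 3-(benzyloxy)-4-(methoxymethoxy)benzaldehyde
Conditions: BnBr (1.2 equiv), K2CO3, DMF, rt
Reagents that add atoms: benzyl bromide, BrCc1ccccc1
Why: Williamson O-benzylation of the remaining phenol under basic conditions that leave the MOM acetal and the aldehyde untouched.

Step 3
Reactants: 3 3-(benzyloxy)-4-(methoxymethoxy)benzaldehyde
Product: 4 2-(benzyloxy)-4-ethynyl-1-(methoxymethoxy)benzene
Conditions: dimethyl (1-diazo-2-oxopropyl)phosphonate (1.3 equiv), K2CO3 (2 equiv), MeOH, 0 °C to rt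
Reagents that add atoms: dimethyl (1-diazo-2-oxopropyl)phosphonate, CC(=O)C(=[N+]=[N-])P(=O)(OC)OC
Why: Seyferth–Gilbert homologation in its Ohira–Bestmann form converts an aryl aldehyde into the terminal alkyne in methanolic carbonate, to which MOM and benzyl ethers are inert.

Step 4
Reactants: 4 2-(benzyloxy)-4-ethynyl-1-(methoxymethoxy)benzene
Product: 6 3-[3-(benzyloxy)-4-(methoxymethoxy)phenyl]propiolic acid, via lithium acetylide 5 (not isolated)
Conditions: n-BuLi (1.05 equiv), THF, −78 °C; CO2 (gas), −78 to 0 °C; cold 0.5 M HCl to pH 3, rapid extraction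
Reagents that add atoms: carbon dioxide, O=C=O
Why: The alkyne C–H is deprotonated much faster than any ring position is metalated at −78 °C and the acetylide is carboxylated by CO2 (acetylide carboxylation); the brief cold acidic work-up should spare the MOM ether.

Step 5
Reactants: 7 phloroglucinol
Product: 8 3,5-bis(methoxymethoxy)phenol
Conditions: MOMCl (2.1 equiv), i-Pr2NEt (2.3 equiv), DMF, 0 °C to rt; chromatography
Reagents that add atoms: chloromethyl methyl ether, COCCl
Why: Twofold Williamson-type alkylation of a triphenol whose hydroxyls are all equivalent, so only the degree of alkylation has to be sorted by chromatography and the mono-ether can be recycled.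

Step 6
Reactants: 8 3,5-bis(methoxymethoxy)phenol
Product: 9 2-bromo-3,5-bis(methoxymethoxy)phenol
Conditions: NBS (1.0 equiv), i-Pr2NH (10 mol%), CH2Cl2, −78 to 0 °C
Reagents that add atoms: N-bromosuccinimide, O=C1CCC(=O)N1Br
Why: Amine-catalysed electrophilic bromination with NBS is delivered by hydrogen bonding to the phenol OH onto an ortho carbon, which is also favoured over C4 statistically (two sites) and sterically (C4 lies between two MOM ethers); one equivalent at low temperature limits dibromination.

Step 7
Reactants: 9 2-bromo-3,5-bis(methoxymethoxy)phenol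
Product: 12 3,5-bis(methoxymethoxy)-2-(trimethylsilyl)phenyl trifluoromethanesulfonate, via aryl trimethylsilyl ether 10 (not isolated), via lithium 2-silylphenoxide 11 (not isolated)
Conditions: HMDS, THF, 65 °C, then evaporate; n-BuLi (1.1 equiv), THF, −78 °C; Tf2O (1.2 equiv), −78 to 0 °C
Reagents that add atoms: hexamethyldisilazane, C[Si](C)(C)N[Si](C)(C)C; trifluoromethanesulfonic anhydride, O=S(=O)(OS(=O)(=O)C(F)(F)F)C(F)(F)F
Why: O-Silylation followed by bromine–lithium exchange triggers a 1,3 O-to-C silyl shift (retro-Brook rearrangement) to the ortho-silyl phenoxide, which is triflated in the same flask; exchange at −78 °C outruns MOM-directed ring deprotonation.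

Step 8
Reactants: 6 3-[3-(benzyloxy)-4-(methoxymethoxy)phenyl]propiolic acid; 12 3,5-bis(methoxymethoxy)-2-(trimethylsilyl)phenyl trifluoromethanesulfonate
Product: 14 1-[2-hydroxy-4,6-bis(methoxymethoxy)phenyl]-3-[3-(benzyloxy)-4-(methoxymethoxy)phenyl]prop-2-yn-1-one, via 3,5-bis(methoxymethoxy)benzyne 13 (not isolated)
Conditions: 6 (1.0 equiv), 12 (1.3 equiv), CsF (4 equiv), THF, sealed tube, 125 °C; aq. NH4Cl
Reagents that add atoms: none
Why: Fluoride attacks silicon of 12 and loss of triflate gives benzyne 13; the cesium carboxylate of 6 adds through oxygen, and the resulting aryl anion attacks the ester carbonyl through a four-membered tetrahedral intermediate that opens to the ortho-acyl phenoxide, so the aryne is inserted into the acyl C–O bond with formation of O1–C8a and C4a–C4. The closest known reaction type is the fluoride-induced insertion of arynes into carboxylic acid C–O bonds (O-arylation followed by an anionic acyl shift of the ortho-Fries kind), which accepts arylpropiolic acids. No ring is closed here: ring C stays open as the ynone and is closed in step 9. No stereocentre is formed. The step needs regioselective addition to the unsymmetrical aryne, and this is secured by the MOM ether next to the triple bond, which stabilises negative charge on the adjacent carbon inductively, so oxygen adds at the distal carbon (future C8a) and the acyl group lands beside the alkoxy group (future C4a, next to C5–O). Acyl transfer is favoured over simple protonation of the aryl anion by the aprotic medium and the high temperature.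

Step 9
Reactants: 14 1-[2-hydroxy-4,6-bis(methoxymethoxy)phenyl]-3-[3-(benzyloxy)-4-(methoxymethoxy)phenyl]prop-2-yn-1-one
Product: 16 2-[3-(benzyloxy)-4-(methoxymethoxy)phenyl]-5,7-bis(methoxymethoxy)-4H-chromen-4-one, via β-diethylamino enone 15 (not isolated)
Conditions: Et2NH (3 equiv), EtOH, 60 °C
Reagents that add atoms: none
Why: Conjugate addition of the amine to the ynone gives a β-amino enone whose β-carbon is attacked by the phenol in an addition–elimination (overall 6-endo oxa-Michael closure of ring C through O1–C2), which avoids the 5-exo aurone pathway open to simple base catalysis.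

Step 10
Reactants: 16 2-[3-(benzyloxy)-4-(methoxymethoxy)phenyl]-5,7-bis(methoxymethoxy)-4H-chromen-4-one
Product: 18 2-[3-(benzyloxy)-4-(methoxymethoxy)phenyl]-3-hydroxy-5,7-bis(methoxymethoxy)-4H-chromen-4-one, via flavone 2,3-epoxide 17 (not isolated)
Conditions: DMDO (acetone solution, 3 equiv in portions), CH2Cl2, 0 °C to rt; then p-TsOH·H2O (5 mol%), CH2Cl2, 0 °C
Reagents that add atoms: dimethyldioxirane, CC1(C)OO1
Why: Dimethyldioxirane epoxidises the C2=C3 enol-ether double bond under neutral conditions and a trace of acid opens the epoxide at C2 (cation stabilised by O1 and ring B), loss of the C3 proton giving the flavonol (epoxidation then ring opening); the two stereocentres of the racemic epoxide vanish on aromatisation.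

Step 11
Reactants: 18 2-[3-(benzyloxy)-4-(methoxymethoxy)phenyl]-3-hydroxy-5,7-bis(methoxymethoxy)-4H-chromen-4-one
Product: 19 3-(benzyloxy)-2-[3-(benzyloxy)-4-(methoxymethoxy)phenyl]-5,7-bis(methoxymethoxy)-4H-chromen-4-one
Conditions: BnBr (1.3 equiv), K2CO3, DMF, rt
Reagents that add atoms: benzyl bromide, BrCc1ccccc1
Why: The acidic 3-hydroxyl is the only free OH and is benzylated as its potassium salt (Williamson etherification).

Step 12
Reactants: 19 3-(benzyloxy)-2-[3-(benzyloxy)-4-(methoxymethoxy)phenyl]-5,7-bis(methoxymethoxy)-4H-chromen-4-one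
Product: 20 3,3'-di-O-benzylquercetin, i.e. 3-(benzyloxy)-2-[3-(benzyloxy)-4-hydroxyphenyl]-5,7-dihydroxy-4H-chromen-4-one
Conditions: HCl (3 M aq.), MeOH–THF, 50 °C
Reagents that add atoms: none
Why: Acid-catalysed acetal exchange with methanol cleaves all three aryl MOM ethers (the peri 5-O-MOM fastest), while benzyl ethers are stable to these conditions.

Step 13
Reactants: 20 3,3'-di-O-benzylquercetin
Product: 21 3,3'-di-O-benzylquercetin 7,4'-bis(hydrogen sulfate), handled as its dipotassium salt
Conditions: SO3·NMe3 (8 equiv), K2CO3 (8 equiv), DMF, 40 °C; reversed-phase chromatography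
Reagents that add atoms: sulfur trioxide–trimethylamine complex, C[N+](C)(C)S(=O)(=O)[O-]
Why: O-Sulfonation with the sulfur trioxide–amine complex takes place at the two acidic, accessible phenols (7-OH and 4'-OH); 5-OH is held in a strong hydrogen bond to the C4 carbonyl and should stay free, and 3-O and 3'-O are blocked as benzyl ethers.

Step 14
Reactants: 21 3,3'-di-O-benzylquercetin 7,4'-bis(hydrogen sulfate) (dipotassium salt)
Product: 22 3',5-dihydroxy-4',7-bis(sulfooxy)flavonol
Conditions: H2 (1 atm), Pd/C (10 wt%), MeOH–H2O, rt; filter; aq. HCl to pH 1.5 at 0 °C, C18 solid-phase extraction (desalting), freeze-drying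
Reagents that add atoms: none
Why: Catalytic hydrogenolysis cleaves the two O-benzyl bonds without touching aryl sulfate salts or the chromone double bond, and brief cold acidification with reversed-phase desalting then releases the acid form.

Compound list
1 | 3,4-dihydroxybenzaldehyde | O=Cc1ccc(O)c(O)c1 | starting material
2 | 3-hydroxy-4-(methoxymethoxy)benzaldehyde | O=Cc1ccc(OCOC)c(O)c1 | intermediate
3 | 3-(benzyloxy)-4-(methoxymethoxy)benzaldehyde | O=Cc1ccc(OCOC)c(OCc2ccccc2)c1 | intermediate
4 | 2-(benzyloxy)-4-ethynyl-1-(methoxymethoxy)benzene | C#Cc1ccc(OCOC)c(OCc2ccccc2)c1 | intermediate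
5 | lithium [3-(benzyloxy)-4-(methoxymethoxy)phenyl]acetylide (formed in the flask) | [Li]C#Cc1ccc(OCOC)c(OCc2ccccc2)c1 | intermediate
6 | 3-[3-(benzyloxy)-4-(methoxymethoxy)phenyl]propiolic acid | OC(=O)C#Cc1ccc(OCOC)c(OCc2ccccc2)c1 | intermediate
7 | phloroglucinol (benzene-1,3,5-triol) | Oc1cc(O)cc(O)c1 | starting material
8 | 3,5-bis(methoxymethoxy)phenol | COCOc1cc(O)cc(OCOC)c1 | intermediate
9 | 2-bromo-3,5-bis(methoxymethoxy)phenol | COCOc1cc(O)c(Br)c(OCOC)c1 | intermediate
10 | [2-bromo-3,5-bis(methoxymethoxy)phenoxy]trimethylsilane (formed in the flask) | COCOc1cc(O[Si](C)(C)C)c(Br)c(OCOC)c1 | intermediate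
11 | lithium 3,5-bis(methoxymethoxy)-2-(trimethylsilyl)phenoxide (formed in the flask) | COCOc1cc([O-])c([Si](C)(C)C)c(OCOC)c1.[Li+] | intermediate
12 | 3,5-bis(methoxymethoxy)-2-(trimethylsilyl)phenyl trifluoromethanesulfonate | COCOc1cc(OCOC)c([Si](C)(C)C)c(OS(=O)(=O)C(F)(F)F)c1 | intermediate
13 | 3,5-bis(methoxymethoxy)benzyne (formed in the flask) | COCOC1=CC(OCOC)=CC#C1 | intermediate
14 | 1-[2-hydroxy-4,6-bis(methoxymethoxy)phenyl]-3-[3-(benzyloxy)-4-(methoxymethoxy)phenyl]prop-2-yn-1-one | O=C(C#Cc1ccc(OCOC)c(OCc2ccccc2)c1)c1c(O)cc(OCOC)cc1OCOC | intermediate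
15 | 3-(diethylamino)-1-[2-hydroxy-4,6-bis(methoxymethoxy)phenyl]-3-[3-(benzyloxy)-4-(methoxymethoxy)phenyl]prop-2-en-1-one (formed in the flask, alkene geometry undefined) | O=C(C=C(N(CC)CC)c1ccc(OCOC)c(OCc2ccccc2)c1)c1c(O)cc(OCOC)cc1OCOC | intermediate
16 | 2-[3-(benzyloxy)-4-(methoxymethoxy)phenyl]-5,7-bis(methoxymethoxy)-4H-chromen-4-one (3'-O-benzyl-5,7,4'-tri-O-MOM-luteolin) | O=c1cc(-c2ccc(OCOC)c(OCc3ccccc3)c2)oc2cc(OCOC)cc(OCOC)c12 | intermediate
17 | 2,3-epoxide of flavone 16 (formed in the flask, racemic, cis-fused oxirane across C2–C3) | O=C1C2OC2(c2ccc(OCOC)c(OCc3ccccc3)c2)Oc2cc(OCOC)cc(OCOC)c21 | intermediate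
18 | 2-[3-(benzyloxy)-4-(methoxymethoxy)phenyl]-3-hydroxy-5,7-bis(methoxymethoxy)-4H-chromen-4-one (3'-O-benzyl-5,7,4'-tri-O-MOM-quercetin) | O=c1c(O)c(-c2ccc(OCOC)c(OCc3ccccc3)c2)oc2cc(OCOC)cc(OCOC)c12 | intermediate
19 | 3-(benzyloxy)-2-[3-(benzyloxy)-4-(methoxymethoxy)phenyl]-5,7-bis(methoxymethoxy)-4H-chromen-4-one | O=c1c(OCc2ccccc2)c(-c2ccc(OCOC)c(OCc3ccccc3)c2)oc2cc(OCOC)cc(OCOC)c12 | intermediate
20 | 3,3'-di-O-benzylquercetin | O=c1c(OCc2ccccc2)c(-c2ccc(O)c(OCc3ccccc3)c2)oc2cc(O)cc(O)c12 | intermediate
21 | 3,3'-di-O-benzylquercetin 7,4'-bis(hydrogen sulfate), handled as its dipotassium salt | O=c1c(OCc2ccccc2)c(-c2ccc(OS(=O)(=O)O)c(OCc3ccccc3)c2)oc2cc(OS(=O)(=O)O)cc(O)c12 | intermediate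
22 | 3',5-dihydroxy-4',7-bis(sulfooxy)flavonol (quercetin 7,4'-bis(hydrogen sulfate)) | O=c1c(O)c(-c2ccc(OS(=O)(=O)O)c(O)c2)oc2cc(OS(=O)(=O)O)cc(O)c12 | target

Total step count: 14.
Longest linear sequence: 11 steps (steps 1–4 and 8–14, from 3,4-dihydroxybenzaldehyde); the ring A arm (steps 5–7) joins at step 8.

Steps most likely to fail

Step 8. Several processes can go wrong here:
- the cesium arylpropiolate may lose CO2 at 125 °C;
- the aryl anion may be protonated before the acyl shift, so the reaction stops at the aryl ester;
- the product phenoxide may be arylated by surplus aryne;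
- the phenoxide may close ring C unselectively (5-exo against 6-endo) under the hot fluoride conditions.

Fallback, setting out from acid 6 and bromophenol 9 and returning at ynone 14: acid 6 is condensed with N,O-dimethylhydroxylamine (EDC·HCl, N-methylmorpholine, CH2Cl2, 0 °C) to the Weinreb amide F1. Bromophenol 9 is treated with n-BuLi (2.2 equiv, THF, −78 °C), which deprotonates the hydroxyl and exchanges bromine, to give the O,C-dilithio species F2. Addition of F1 at −78 °C and a cold mildly acidic quench should release ynone 14 from the stable tetrahedral chelate. The same C4a–C4 bond is made by aryllithium acylation instead of aryne insertion.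

Step 10. Long exposure to DMDO may oxidise benzylic or acetal C–H bonds, and the acid used to open the epoxide may strip the labile 5-O-MOM group. Fallback, setting out from flavone 16 and returning at flavonol 18: deprotonation at C3 with LDA (THF, −78 °C) gives the 3-lithioflavone F3. Trapping with B(OMe)3 gives the dimethyl flavon-3-ylboronate F4, and oxidation in the same flask (H2O2, AcOH, 0 °C) should give 18. This C3 lithiation–borylation–oxidation runs under basic and then mildly oxidising conditions that MOM and benzyl ethers tolerate.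

Step 6. Bromination may go to C4 (para to OH) or run on to the dibromide, giving a mixture that is hard to separate and a wrongly placed silyl group later. Fallback, setting out from phenol 8 and returning at triflate 12, bypassing steps 6 and 7: phenol 8 is carbamoylated (i-PrNCO, cat. Et3N, CH2Cl2) to the N-isopropylcarbamate F5. A one-pot sequence (TBSOTf/TMEDA, Et2O, 0 °C; n-BuLi/TMEDA, −78 °C; TMSCl; acidic work-up) silylates nitrogen transiently, metalates the ring carbon between the carbamate and MOM oxygens (directed ortho-metalation) and traps it on carbon, giving the ortho-silyl carbamate F6. Treatment with DBU/Et2NH in MeCN at 40 °C unmasks the silylphenol F7 in the flask, which is triflated directly with PhNTf2 to give 12.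

Further compounds
F1 | step 8 | N-methoxy-N-methyl-3-[3-(benzyloxy)-4-(methoxymethoxy)phenyl]propiolamide | CON(C)C(=O)C#Cc1ccc(OCOC)c(OCc2ccccc2)c1
F2 | step 8 | lithium 2-lithio-3,5-bis(methoxymethoxy)phenoxide | [Li]c1c([O-])cc(OCOC)cc1OCOC.[Li+]
F3 | step 10 | 3-lithio derivative of flavone 16 | [Li]c1c(-c2ccc(OCOC)c(OCc3ccccc3)c2)oc2cc(OCOC)cc(OCOC)c2c1=O
F4 | step 10 | dimethyl {2-[3-(benzyloxy)-4-(methoxymethoxy)phenyl]-5,7-bis(methoxymethoxy)-4-oxo-4H-chromen-3-yl}boronate | COB(OC)c1c(-c2ccc(OCOC)c(OCc3ccccc3)c2)oc2cc(OCOC)cc(OCOC)c2c1=O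
F5 | step 6 | 3,5-bis(methoxymethoxy)phenyl N-isopropylcarbamate | CC(C)NC(=O)Oc1cc(OCOC)cc(OCOC)c1
F6 | step 6 | 3,5-bis(methoxymethoxy)-2-(trimethylsilyl)phenyl N-isopropylcarbamate | CC(C)NC(=O)Oc1cc(OCOC)cc(OCOC)c1[Si](C)(C)C
F7 | step 6 | 3,5-bis(methoxymethoxy)-2-(trimethylsilyl)phenol | COCOc1cc(O)c([Si](C)(C)C)c(OCOC)c1
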